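## Retrosynthetic overview

1. Enabling feature: ring C (C8, C9, C11, C12, C13, C14) is a cyclohexane that shares the C8–C9 edge with ring B and carries one-carbon arms on the neighbouring atoms C13 and C14. With a C11=C12 double bond and the C14 arm as an aldehyde, it is the retron of a type 1 intramolecular Diels–Alder reaction whose tether is the C10–C5–C6–C7 chain of ring B.
2. Late disconnections: C24 acetoxy acetal ⇒ lactol ⇒ bridged 1,3-dioxolan-4-one (C25 acetal of the C13 aldehyde with the C17 α-hydroxy acid) ⇒ acetal exchange from a 2-tert-butyl-dioxolanone. C16–C17 ⇒ aldol of the (S)-malic acid dioxolanone enolate (sets C16 and C17). C15–C16 ⇒ one-carbon homologation of the cycloadduct aldehyde (removes the activating oxygen).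
3. Key disconnection: C8–C9 and C13–C14 ⇒ a monocyclic (E,E,E)-trienal on ring A. Ring A with C5 and C10 ⇒ (+)-sclareolide, opened between C8 and C9 by alkoxy-radical β-scission.
4. Ring order: ring A (chiral pool); rings B and C together (step 8); the dioxolane and oxepane rings together (step 18).

Key step: step 8

Remark (numbering): ring A = C1–C5, C10; ring B = C5–C10; ring C = C8, C9, C11–C14; C15–C16–C17 is the chain on C14; C18–C19 is the CH2CO2H arm on C17; C24 is the acetoxy acetal carbon on C17; C25 is the acetal CH on C13. α/β refer to the usual terpenoid drawing with the C10 methyl β. In this numbering the target is 5S,8S,9S,10S,13S,14R,16R,17R,24R,25R.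

Remark (assumption): the C24 acetate of the target lies on the convex face of the dioxabicyclo[4.2.1]nonane (anti to the C13–C16 bridge, syn to C18). Acylation of the lactol is expected to give this anomer.

## Route

Step 1
Reactants: 1 (+)-sclareolide
Product: 3 methyl 2-[(1R,2R,4aS,8aS)-2-hydroxy-2,5,5,8a-tetramethyldecahydronaphthalen-1-yl]acetate, via potassium carboxylate 2 (not isolated)
Conditions: KOH, MeOH, reflux; evaporation; MeI, DMF, rt
Reagents that add atoms: potassium hydroxide [K+].[OH-]; iodomethane CI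
Why: Saponification of the γ-lactone and SN2 methylation of the carboxylate open the lactone without touching a stereocentre and free the tertiary C8 hydroxyl needed for the radical scission.

Step 2
Reactants: 3 methyl hydroxy ester
Product: 5 methyl (2E)-3-[(1R,2S)-1,3,3-trimethyl-2-(3-oxobutyl)cyclohexyl]prop-2-enoate, via β-iodo ester 4 (not isolated)
Conditions: PhI(OAc)2, I2, CH2Cl2, visible light, rt; then DBU, rt
Reagents that add atoms: none
Why: Hypoiodite fragmentation: the tertiary C8 alkoxy radical has no 1,5-hydrogen within reach and undergoes β-scission of the C8–C9 bond (secondary radical, loss of the 1,3-diaxial methyl strain) to the methyl ketone, the C9 radical is trapped by iodine, and E1cB elimination of the β-iodo ester gives the E-enoate while C5 and C10 stay as in 1.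

Step 3
Reactants: 5 keto enoate
Product: 7 (1S,2S)-1,3,3-trimethyl-2-(3-oxobutyl)cyclohexane-1-carbaldehyde, via ozonide 6 (not isolated)
Conditions: O3, CH2Cl2, −78 °C; then PPh3, −78 °C → rt
Reagents that add atoms: ozone [O-][O+]=O
Why: Ozonolysis of the only C=C bond with reductive work-up uncovers C9 as a non-enolisable aldehyde on the quaternary C10.

Step 4
Reactants: 7 keto aldehyde
Product: 8 ethyl (2E,4E)-5-[(1R,2S)-1,3,3-trimethyl-2-(3-oxobutyl)cyclohexyl]penta-2,4-dienoate
Conditions: (EtO)2P(O)CH2CH=CHCO2Et, LiN(SiMe3)2, THF, −78 → 0 °C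
Reagents that add atoms: triethyl 4-phosphonocrotonate CCOC(=O)/C=C/CP(=O)(OCC)OCC
Why: Vinylogous Horner–Wadsworth–Emmons olefination takes the aldehyde and leaves the much less electrophilic methyl ketone, and should give the E,E-dienoate (C9=C11 and C12=C13) as the favoured isomer.

Step 5
Reactants: 8 dienoate ketone
Product: 9 ethyl (2E,4E)-5-[(1R,2S)-2-[(3E)-5-[methoxy(methyl)amino]-3-methyl-5-oxopent-3-en-1-yl]-1,3,3-trimethylcyclohexyl]penta-2,4-dienoate
Conditions: (EtO)2P(O)CH2C(O)N(OMe)Me, NaH, THF, 0 → 60 °C; chromatography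
Reagents that add atoms: diethyl [2-[methoxy(methyl)amino]-2-oxoethyl]phosphonate CCOP(=O)(CC(=O)N(C)OC)OCC
Why: Horner–Wadsworth–Emmons olefination of the methyl ketone with the Weinreb amide phosphonate should give mainly the E trisubstituted alkene (long chain trans to the amide), the minor Z isomer being removed by chromatography.

Step 6
Reactants: 9 Weinreb amide dienoate
Product: 10 (2E)-5-[(1S,2R)-2-[(1E,3E)-5-hydroxypenta-1,3-dien-1-yl]-2,6,6-trimethylcyclohexyl]-3-methylpent-2-enal
Conditions: i-Bu2AlH (4 equiv), CH2Cl2, −78 °C; aq. KNaC4H4O6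
Reagents that add atoms: none
Why: One hydride reagent brings both ends to the needed oxidation level, since the dienoate is reduced to the primary dienol while the Weinreb amide stops at the chelated aluminium hemiaminal and releases the enal on hydrolysis.

Step 7
Reactants: 10 hydroxy trienal
Product: 11 (2E)-5-[(1S,2R)-2-[(1E,3E)-5-(tert-butyldiphenylsilyloxy)penta-1,3-dien-1-yl]-2,6,6-trimethylcyclohexyl]-3-methylpent-2-enal
Conditions: TBDPSCl, imidazole, CH2Cl2, 0 °C → rt
Reagents that add atoms: tert-butyl(chloro)diphenylsilane CC(C)(C)[Si](Cl)(c1ccccc1)c1ccccc1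
Why: Silylation of the primary alcohol gives a robust ether that keeps the diene electron-rich and should survive the Lewis acid of step 8 and the aqueous acid of step 11.

Step 8
Reactants: 11 silylated trienal
Product: 12 cycloadduct aldehyde (rings A/B/C trans-anti-trans; C11=C12; 8β-CH3; 9α-H; C14 formyl β equatorial; C13 CH2OTBDPS β axial)
Conditions: Me2AlCl (1.1 equiv), CH2Cl2, −78 → −20 °C; then 1 M HCl
Reagents that add atoms: none
Why: Me2AlCl binds the aldehyde oxygen of the s-trans enal and lowers its LUMO, so that the (E,E)-diene C9=C11–C12=C13 and the trisubstituted alkene C14=C8 combine in a concerted, asynchronous [4+2] cycloaddition in which the C8–C9 bond (to the β-carbon of the enal) runs ahead of the C13–C14 bond. The closest known reaction type is the Lewis-acid-promoted type 1 intramolecular Diels–Alder reaction of terminally activated 1,7,9-decatrienals and -trienones, which gives trans-fused octalins, also with β-methyl dienophiles that end as angular methyl groups. Ring B closes as the six-membered ring spanned by the four-atom tether C10–C5–C6–C7 in a chair-like array, and ring C closes as the cyclohexene of the [4+2] event itself. C8 and C14 are fixed relative to each other by the E geometry of the enal (CH3 and CHO cis), C9 and C13 by the E,E geometry of the diene (the C13 arm cis to the C9–C10 bond, hence axial, to be corrected in step 17), the trans B/C fusion (8β-CH3, 9α-H) by the endo position of the complexed carbonyl under the diene, and the absolute sense by ring A, whose C10–C9 and C5–C6 bonds are trans-diequatorial and hold the tether in one chair with the C10 methyl axial. The step needs endo over exo selectivity and a single diene face: the Lewis acid should secure the first, and the exo and opposite-face alternatives would have to place C14 or C11 axial on the forming ring B or fold the tether into a boat.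

Step 9
Reactants: 12 cycloadduct aldehyde
Product: 13 saturated tricyclic aldehyde (11,12-dihydro-12)
Conditions: H2 (1 atm), Pd/C, EtOAc, rt
Reagents that add atoms: none
Why: Heterogeneous hydrogenation saturates the cis-disubstituted C11=C12 bond (no new stereocentre) before C13 becomes an aldehyde α-carbon, so that the later epimerisation cannot pull the double bond into conjugation.

Step 10
Reactants: 13 saturated tricyclic aldehyde
Product: 14 methyl enol ether (C14–CH=CH–OCH3; E/Z mixture)
Conditions: Ph3P(CH2OMe)Cl, KN(SiMe3)2, THF, 0 °C → rt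
Reagents that add atoms: (methoxymethyl)triphenylphosphonium chloride COC[P+](c1ccccc1)(c1ccccc1)c1ccccc1.[Cl-]
Why: Wittig methoxymethylenation works on hindered aldehydes and adds C16, and the C14 arm is already equatorial so the basic ylide cannot erode that centre.

Step 11
Reactants: 14 methyl enol ether
Product: 15 homologous aldehyde (C14–CH2–CHO; C16 aldehyde)
Conditions: 1 M HCl, THF, rt
Reagents that add atoms: water O
Why: Acid hydrolysis of the enol ether completes the one-carbon homologation, the activating C15 oxygen of the cycloadduct having left as triphenylphosphine oxide in step 10.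

Step 12
Reactants: 16 (S)-malic acid; 17 pivalaldehyde
Product: 18 2-[(2S,4S)-2-tert-butyl-5-oxo-1,3-dioxolan-4-yl]acetic acid (cis)
Conditions: TsOH·H2O (cat.), H2SO4 (cat.), pentane, reflux, Dean–Stark; recrystallisation
Reagents that add atoms: none
Why: Acid-catalysed acetalisation of the α-hydroxy acid (self-regeneration of stereocentres) gives the cis dioxolanone, whose acetal centre stores the configuration of the malic acid carbon that is about to become trigonal.

Step 13
Reactants: 15 C16 aldehyde; 18 dioxolanone acid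
Product: 21 (16R,17R) acetate acid: 2-[(2S,4R)-2-tert-butyl-4-[(1R)-1-acetoxy-2-(tricyclyl)ethyl]-5-oxo-1,3-dioxolan-4-yl]acetic acid, via dilithium enolate 19 (not isolated), via dilithium aldolate 20 (not isolated)
Conditions: 18, LiN(SiMe3)2 (2.1 equiv), THF, −78 °C; 15, −78 °C; Ac2O, −78 → 0 °C; aq. HCl to pH 3
Reagents that add atoms: acetic anhydride CC(=O)OC(C)=O
Why: Aldol addition of the dioxolanone enolate: the aldehyde should add anti to the tert-butyl group (C17, overall retention with respect to the malic acid hydrogen) through a closed Zimmerman–Traxler chair with the aldehyde chain equatorial, which places the C16 oxygen anti to the ring oxygen (16R), and acetylation of the lithium aldolate in the flask blocks retro-aldol cleavage and γ-lactonisation onto C19.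

Step 14
Reactants: 21 acetate acid
Product: 22 benzyl ester of 21
Conditions: BnBr, Cs2CO3, DMF, rt
Reagents that add atoms: benzyl bromide BrCc1ccccc1
Why: O-Alkylation of the caesium carboxylate masks C19 as an ester that is inert to the borane of step 19 and is removed at the end under neutral conditions.

Step 15
Reactants: 22 benzyl ester
Product: 23 primary alcohol (C25–OH; axial CH2OH on C13)
Conditions: Bu4NF, AcOH (1:1), THF, rt
Reagents that add atoms: none
Why: Buffered fluoride cleaves the silyl ether without attacking the acetate, the benzyl ester or the dioxolanone.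

Step 16
Reactants: 23 primary alcohol
Product: 24 axial C25 aldehyde (13α-H)
Conditions: Dess–Martin periodinane, CH2Cl2, rt
Reagents that add atoms: none
Why: Dess–Martin oxidation gives the aldehyde under non-basic conditions that leave the esters and the acylal alone.

Step 17
Reactants: 24 axial aldehyde
Product: 25 equatorial C25 aldehyde (13β-H; 13S as in the target)
Conditions: DBU (0.2 equiv), CH2Cl2, rt
Reagents that add atoms: none
Why: Base-mediated epimerisation through the enolate moves the formyl group from the axial position, where it is 1,3-diaxial to the C8 methyl, to the equatorial one, the aldehyde α-hydrogen being far more acidic than any other C–H in the molecule.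

Step 18
Reactants: 25 equatorial aldehyde
Product: 26 bridged dioxolanone (2,8-dioxabicyclo[4.2.1]nonan-9-one fused to ring C; C25 acetal; C24 lactone carbonyl)
Conditions: TsOH·H2O (0.1 equiv), benzene (0.005 M), 80 °C, slow distillation of t-BuCHO
Reagents that add atoms: none
Why: Acid-catalysed acetal exchange at the acetal carbon of the 1,3-dioxolan-4-one, the same equilibrium by which such dioxolanones form and epimerise: the C13 aldehyde replaces pivalaldehyde, which distils off, the oxepane and the new dioxolanone close together, and C25 can only take the configuration in which the bridge is cis to the C16 arm on C17.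

Step 19
Reactants: 26 bridged dioxolanone
Product: 27 bridged lactol (C24–OH; anomeric mixture)
Conditions: Sia2BH (3 equiv), THF, 0 °C → rt; pH 7 buffer
Reagents that add atoms: none
Why: Disiamylborane reduces lactones to lactols and leaves acetate and benzyl esters alone (as in the reduction of acylated aldonolactones), and the acylal-type carbonyl C24 is the most electrophilic one in the molecule.

Step 20
Reactants: 27 bridged lactol
Product: 28 benzyl ester of the target (16,24-diacetate; 24R)
Conditions: Ac2O, pyridine, DMAP (cat.), CH2Cl2, 0 °C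
Reagents that add atoms: acetic anhydride CC(=O)OC(C)=O
Why: Acylation of the interconverting lactol anomers should take place at the hydroxyl on the convex face, anti to the C13–C16 bridge, and give the 24R acetate.

Step 21
Reactants: 28 benzyl ester
Product: 29 CNP0138244.2 (target)
Conditions: H2 (1 atm), Pd/C, EtOAc, rt
Reagents that add atoms: none
Why: Hydrogenolysis of the benzyl ester frees the C19 acid under neutral conditions that leave both acetates and the bicyclic acetal untouched.

## Compound list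

1 | (+)-sclareolide, (3aR,5aS,9aS,9bR)-3a,6,6,9a-tetramethyldecahydronaphtho[2,1-b]furan-2(1H)-one | O=C1C[C@H]2[C@@](O1)(C)CC[C@H]1C(C)(C)CCC[C@]21C | starting material
2 | potassium 2-[(1R,2R,4aS,8aS)-2-hydroxy-2,5,5,8a-tetramethyldecahydronaphthalen-1-yl]acetate | [K+].[O-]C(=O)C[C@H]2[C@@](O)(C)CC[C@H]1C(C)(C)CCC[C@]21C | intermediate (not isolated)
3 | methyl 2-[(1R,2R,4aS,8aS)-2-hydroxy-2,5,5,8a-tetramethyldecahydronaphthalen-1-yl]acetate | COC(=O)C[C@H]2[C@@](O)(C)CC[C@H]1C(C)(C)CCC[C@]21C | intermediate
4 | methyl 3-iodo-3-[(1S,2S)-1,3,3-trimethyl-2-(3-oxobutyl)cyclohexyl]propanoate (both C9 epimers) | CC(=O)CC[C@H]1C(C)(C)CCC[C@]1(C)C(I)CC(=O)OC | intermediate (not isolated)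
5 | methyl (2E)-3-[(1R,2S)-1,3,3-trimethyl-2-(3-oxobutyl)cyclohexyl]prop-2-enoate | CC(=O)CC[C@H]1C(C)(C)CCC[C@]1(C)/C=C/C(=O)OC | intermediate
6 | secondary ozonide of 5 (1,2,4-trioxolane across C9 and C11) | CC(=O)CC[C@H]1C(C)(C)CCC[C@]1(C)C1OOC(C(=O)OC)O1 | intermediate (not isolated)
7 | (1S,2S)-1,3,3-trimethyl-2-(3-oxobutyl)cyclohexane-1-carbaldehyde | CC(=O)CC[C@H]1C(C)(C)CCC[C@]1(C)C=O | intermediate
8 | ethyl (2E,4E)-5-[(1R,2S)-1,3,3-trimethyl-2-(3-oxobutyl)cyclohexyl]penta-2,4-dienoate | CC(=O)CC[C@H]1C(C)(C)CCC[C@]1(C)/C=C/C=C/C(=O)OCC | intermediate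
9 | ethyl (2E,4E)-5-[(1R,2S)-2-[(3E)-5-[methoxy(methyl)amino]-3-methyl-5-oxopent-3-en-1-yl]-1,3,3-trimethylcyclohexyl]penta-2,4-dienoate | CON(C)C(=O)/C=C(\C)CC[C@H]1C(C)(C)CCC[C@]1(C)/C=C/C=C/C(=O)OCC | intermediate
10 | (2E)-5-[(1S,2R)-2-[(1E,3E)-5-hydroxypenta-1,3-dien-1-yl]-2,6,6-trimethylcyclohexyl]-3-methylpent-2-enal | O=C/C=C(\C)CC[C@H]1C(C)(C)CCC[C@]1(C)/C=C/C=C/CO | intermediate
11 | (2E)-5-[(1S,2R)-2-[(1E,3E)-5-(tert-butyldiphenylsilyloxy)penta-1,3-dien-1-yl]-2,6,6-trimethylcyclohexyl]-3-methylpent-2-enal | O=C/C=C(\C)CC[C@H]1C(C)(C)CCC[C@]1(C)/C=C/C=C/CO[Si](c1ccccc1)(c1ccccc1)C(C)(C)C | intermediate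
12 | cycloadduct: trans-anti-trans tricycle (rings A/B/C) with C11=C12; 5α-H, 8β-CH3, 9α-H, 10β-CH3; CHO (C15) β-equatorial on C14 (14α-H); CH2OTBDPS (C25) β-axial on C13 (13α-H) | O=C[C@@H]1[C@H](CO[Si](c2ccccc2)(c2ccccc2)C(C)(C)C)C=C[C@H]2[C@@]1(C)CC[C@H]1C(C)(C)CCC[C@]21C | intermediate
13 | 11,12-dihydro derivative of 12 (saturated tricyclic aldehyde) | O=C[C@@H]1[C@H](CO[Si](c2ccccc2)(c2ccccc2)C(C)(C)C)CC[C@H]2[C@@]1(C)CC[C@H]1C(C)(C)CCC[C@]21C | intermediate
14 | methyl enol ether of 13 (C14–CH=CH–OCH3, E/Z mixture) | COC=C[C@@H]1[C@H](CO[Si](c2ccccc2)(c2ccccc2)C(C)(C)C)CC[C@H]2[C@@]1(C)CC[C@H]1C(C)(C)CCC[C@]21C | intermediate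
15 | homologous aldehyde (C14–CH2–CHO; otherwise as 13) | O=CC[C@@H]1[C@H](CO[Si](c2ccccc2)(c2ccccc2)C(C)(C)C)CC[C@H]2[C@@]1(C)CC[C@H]1C(C)(C)CCC[C@]21C | intermediate
16 | (S)-malic acid | O[C@@H](CC(=O)O)C(=O)O | starting material
17 | pivalaldehyde (2,2-dimethylpropanal) | CC(C)(C)C=O | starting material
18 | 2-[(2S,4S)-2-tert-butyl-5-oxo-1,3-dioxolan-4-yl]acetic acid | CC(C)(C)[C@H]1O[C@@H](CC(=O)O)C(=O)O1 | intermediate
19 | dilithium enolate of 18 | [Li+].[Li+].CC(C)(C)[C@H]1OC(CC(=O)[O-])=C([O-])O1 | intermediate (not isolated)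
20 | dilithium aldolate (16R alkoxide, 17R, C19 carboxylate) | [Li+].[Li+].CC(C)(C)[C@H]1O[C@@](CC(=O)[O-])(C(=O)O1)[C@H]([O-])C[C@@H]1[C@H](CO[Si](c2ccccc2)(c2ccccc2)C(C)(C)C)CC[C@H]2[C@@]1(C)CC[C@H]1C(C)(C)CCC[C@]21C | intermediate (not isolated)
21 | (16R,17R) acetate acid: 2-[(2S,4R)-2-tert-butyl-4-[(1R)-1-acetoxy-2-(tricyclyl)ethyl]-5-oxo-1,3-dioxolan-4-yl]acetic acid, tricyclyl = the C14-linked saturated tricycle of 15 with axial CH2OTBDPS on C13 | CC(C)(C)[C@H]1O[C@@](CC(=O)O)(C(=O)O1)[C@H](OC(C)=O)C[C@@H]1[C@H](CO[Si](c2ccccc2)(c2ccccc2)C(C)(C)C)CC[C@H]2[C@@]1(C)CC[C@H]1C(C)(C)CCC[C@]21C | intermediate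
22 | benzyl ester of 21 | CC(C)(C)[C@H]1O[C@@](CC(=O)OCc2ccccc2)(C(=O)O1)[C@H](OC(C)=O)C[C@@H]1[C@H](CO[Si](c2ccccc2)(c2ccccc2)C(C)(C)C)CC[C@H]2[C@@]1(C)CC[C@H]1C(C)(C)CCC[C@]21C | intermediate
23 | primary alcohol (22 without the silyl group; axial CH2OH on C13) | CC(C)(C)[C@H]1O[C@@](CC(=O)OCc2ccccc2)(C(=O)O1)[C@H](OC(C)=O)C[C@@H]1[C@H](CO)CC[C@H]2[C@@]1(C)CC[C@H]1C(C)(C)CCC[C@]21C | intermediate
24 | axial aldehyde (C25 formyl β-axial on C13; 13α-H) | CC(C)(C)[C@H]1O[C@@](CC(=O)OCc2ccccc2)(C(=O)O1)[C@H](OC(C)=O)C[C@@H]1[C@H](C=O)CC[C@H]2[C@@]1(C)CC[C@H]1C(C)(C)CCC[C@]21C | intermediate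
25 | equatorial aldehyde (C25 formyl α-equatorial on C13; 13β-H) | CC(C)(C)[C@H]1O[C@@](CC(=O)OCc2ccccc2)(C(=O)O1)[C@H](OC(C)=O)C[C@@H]1[C@@H](C=O)CC[C@H]2[C@@]1(C)CC[C@H]1C(C)(C)CCC[C@]21C | intermediate
26 | bridged dioxolanone: target skeleton with C24 as lactone carbonyl, 16-acetate and C19 benzyl ester | O=C1O[C@H]2O[C@]1(CC(=O)OCc3ccccc3)[C@H](OC(C)=O)C[C@@H]1[C@@H]2CC[C@H]2[C@@]1(C)CC[C@H]1C(C)(C)CCC[C@]21C | intermediate
27 | bridged lactol (C24–OH, both anomers; 16-acetate; C19 benzyl ester) | OC1O[C@H]2O[C@]1(CC(=O)OCc3ccccc3)[C@H](OC(C)=O)C[C@@H]1[C@@H]2CC[C@H]2[C@@]1(C)CC[C@H]1C(C)(C)CCC[C@]21C | intermediate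
28 | benzyl ester of the target (16R,24R-diacetate) | CC(=O)O[C@H]1O[C@H]2O[C@]1(CC(=O)OCc3ccccc3)[C@H](OC(C)=O)C[C@@H]1[C@@H]2CC[C@H]2[C@@]1(C)CC[C@H]1C(C)(C)CCC[C@]21C | intermediate
29 | CNP0138244.2 | CC(=O)O[C@H]1O[C@H]2O[C@]1(CC(=O)O)[C@H](OC(C)=O)C[C@@H]1[C@@H]2CC[C@H]2[C@@]1(C)CC[C@H]1C(C)(C)CCC[C@]21C | target

## Step count and risks

Total step count: 21. Longest linear sequence: 20 (steps 1–11 and 13–21; step 12 is the one-step side branch).

Steps most likely to fail:

Step 8. What may go wrong: the exo transition state (cis-fused rings B/C) may compete, or bond formation at the fully substituted dienophile carbon may be so slow that the Lewis acid ionises the dienylic silyl ether first. Fallback (ionic Diels–Alder reaction): setting out from 11, the enal is converted with 1,2-bis(trimethylsilyloxy)ethane and catalytic TMSOTf (CH2Cl2, −78 °C) into the 1,3-dioxolane acetal F1. Catalytic TfOH at −78 °C should open this acetal to the O-alkylated enal cation, a far stronger dienophile that should cyclise with the same endo preference to the cycloadduct dioxolane acetal F2. Mild aqueous acid (PPTS, acetone/H2O) then returns the route at aldehyde 12.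

Step 13. What may go wrong: low facial selectivity at the aldehyde carbon (C16 epimers), or retro-aldol cleavage before the aldolate is acylated. Fallback (acylation, then reduction): setting out from 15, chlorite oxidation (NaClO2, NaH2PO4, 2-methyl-2-butene, t-BuOH/H2O) gives the carboxylic acid F3, and carbonyldiimidazole gives the acyl imidazole F4. C-Acylation of dilithium enolate 19 with F4 (again anti to the tert-butyl group, which fixes C17) gives the C16 ketone acid F5, and benzylation (BnBr, Cs2CO3) gives the keto benzyl ester F6. Reduction with Zn(BH4)2 under chelation control (ketone oxygen and ring oxygen on zinc, hydride anti to the dioxolanone ring) should give the 16R alcohol F7, and acetylation (Ac2O, DMAP, pyridine) rejoins the route at 22.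

Step 18. What may go wrong: ionisation of the acylal is slow, so the exchange may stall at equilibrium or intermolecular exchange (oligomers) may take over. Fallback (reduce first, close by hydrolysis): setting out from 25, the aldehyde is protected as the dimethyl acetal F8 (HC(OMe)3, PPTS, MeOH). The tert-butyl dioxolanone is then reduced with Sia2BH to the 2-tert-butyl-1,3-dioxolan-4-ol F9, now an ordinary and easily hydrolysed acetal. Aqueous acid (AcOH/H2O/THF) should remove methanol and pivalaldehyde so that the C17 hydroxy dialdehyde closes to the bicyclic lactol 27, where the route is rejoined.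

## Further compounds

F1 | step 8 | 1,3-dioxolane acetal of trienal 11 | C1COC(O1)/C=C(\C)CC[C@H]1C(C)(C)CCC[C@]1(C)/C=C/C=C/CO[Si](c1ccccc1)(c1ccccc1)C(C)(C)C
F2 | step 8 | 1,3-dioxolane acetal of cycloadduct 12 | C1COC(O1)[C@@H]1[C@H](CO[Si](c2ccccc2)(c2ccccc2)C(C)(C)C)C=C[C@H]2[C@@]1(C)CC[C@H]1C(C)(C)CCC[C@]21C
F3 | step 13 | carboxylic acid from aldehyde 15 (C14–CH2–CO2H) | OC(=O)C[C@@H]1[C@H](CO[Si](c2ccccc2)(c2ccccc2)C(C)(C)C)CC[C@H]2[C@@]1(C)CC[C@H]1C(C)(C)CCC[C@]21C
F4 | step 13 | acyl imidazole of F3 | O=C(n1ccnc1)C[C@@H]1[C@H](CO[Si](c2ccccc2)(c2ccccc2)C(C)(C)C)CC[C@H]2[C@@]1(C)CC[C@H]1C(C)(C)CCC[C@]21C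
F5 | step 13 | C16 ketone acid (17R; C-acylated dioxolanone) | CC(C)(C)[C@H]1O[C@@](CC(=O)O)(C(=O)O1)C(=O)C[C@@H]1[C@H](CO[Si](c2ccccc2)(c2ccccc2)C(C)(C)C)CC[C@H]2[C@@]1(C)CC[C@H]1C(C)(C)CCC[C@]21C
F6 | step 13 | benzyl ester of F5 | CC(C)(C)[C@H]1O[C@@](CC(=O)OCc2ccccc2)(C(=O)O1)C(=O)C[C@@H]1[C@H](CO[Si](c2ccccc2)(c2ccccc2)C(C)(C)C)CC[C@H]2[C@@]1(C)CC[C@H]1C(C)(C)CCC[C@]21C
F7 | step 13 | 16R alcohol benzyl ester (22 without the acetyl group) | CC(C)(C)[C@H]1O[C@@](CC(=O)OCc2ccccc2)(C(=O)O1)[C@H](O)C[C@@H]1[C@H](CO[Si](c2ccccc2)(c2ccccc2)C(C)(C)C)CC[C@H]2[C@@]1(C)CC[C@H]1C(C)(C)CCC[C@]21C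
F8 | step 18 | dimethyl acetal of aldehyde 25 | CC(C)(C)[C@H]1O[C@@](CC(=O)OCc2ccccc2)(C(=O)O1)[C@H](OC(C)=O)C[C@@H]1[C@@H](C(OC)OC)CC[C@H]2[C@@]1(C)CC[C@H]1C(C)(C)CCC[C@]21C
F9 | step 18 | 2-tert-butyl-1,3-dioxolan-4-ol from F8 (C24 lactol, both anomers) | CC(C)(C)[C@H]1O[C@@](CC(=O)OCc2ccccc2)(C(O)O1)[C@H](OC(C)=O)C[C@@H]1[C@@H](C(OC)OC)CC[C@H]2[C@@]1(C)CC[C@H]1C(C)(C)CCC[C@]21C
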